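**Plan**

1. Retrosynthetic cuts, in order:
   - the ten O-benzyl groups and two C8 bromine caps;
   - both aryl bonds at C4 of the upper (epiafzelechin) unit, C4–C4a (ring A) and C4–C6 (ring D of the epicatechin gallate unit), which turns C4 into an acetal carbon;
   - O1–C2 (phenoxide plus epoxide);
   - the gallate ester.
2. Enabling feature: C4 of the upper unit is a methine bonded to two phloroglucinol-type rings (C4a of ring A, C6 of ring D), so it is a masked aldehyde carbon. Ring A is already held at C2 through O1. One acetal carbon can therefore be arylated twice, once within the molecule, and this closes the pyran ring O1–C2–C3–C4–C4a–C8a.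
3. Forward order: the chain C2–C3–C4 comes from alkyne coupling, Z-reduction and epoxidation, and ring A is then attached through O1. Rings A, B, D, E, F and the galloyl ring are bought. The upper pyran ring (ring C) is the only ring made, and it closes in the operation that also joins the two halves.
4. Stereochemistry: lower C2/C3 come from (−)-epicatechin. Upper C3 and, after SN2 inversion, C2 come from a catalytic enantioselective epoxidation of the Z-alkene (cis-epoxide → syn ether → 2,3-cis). Upper C4 is set by β-face attack anti to 3-OH and 2-aryl (3,4-trans).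
5. Helpers: Br at C8 of each half steers bond formation to C6 of ring D and blocks oligomerisation. Both bromines leave with the benzyl groups in the final hydrogenolysis.

Key step: step 9

Remark: flavan numbering is used throughout. Upper unit = rings A (phloroglucinol), C (pyran), B (4-hydroxyphenyl). Lower unit = rings D, F, E.
Assumption: the compounds marked as starting materials in the compound list, the salen catalyst and all reagents are taken to be commercial.

**Route**

Step 1
Reactants: 1 1-(benzyloxy)-4-iodobenzene; 2 3,3-diethoxyprop-1-yne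
Product: 3 1-(benzyloxy)-4-(3,3-diethoxyprop-1-yn-1-yl)benzene
Conditions: PdCl2(PPh3)2 (2 mol %), CuI (4 mol %), Et3N, THF, rt
Reagents that add atoms: none
Why: Sonogashira coupling of an aryl iodide with a terminal alkyne is reliable, the acetal and the benzyl ether are inert to Pd/Cu/amine, and no stereocentre is formed.

Step 2
Reactants: 3 1-(benzyloxy)-4-(3,3-diethoxyprop-1-yn-1-yl)benzene
Product: 4 1-(benzyloxy)-4-[(1Z)-3,3-diethoxyprop-1-en-1-yl]benzene
Conditions: H2 (1 atm), Lindlar catalyst, quinoline, EtOAc, rt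
Reagents that add atoms: none
Why: Lindlar semihydrogenation delivers both hydrogens syn from the poisoned Pd surface, so the Z-alkene should result, and aryl benzyl ethers and acetals are not touched.

Step 3
Reactants: 4 1-(benzyloxy)-4-[(1Z)-3,3-diethoxyprop-1-en-1-yl]benzene
Product: 5 (2S,3S)-2-[4-(benzyloxy)phenyl]-3-(diethoxymethyl)oxirane (cis-epoxide)
Conditions: (S,S)-Jacobsen Mn(salen)Cl (5 mol %), 4-phenylpyridine N-oxide (25 mol %), aq NaOCl (pH 11.3 buffer), CH2Cl2, 0 °C
Reagents that add atoms: sodium hypochlorite, [Na+].[O-]Cl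
Why: The Jacobsen–Katsuki epoxidation is at its best with cis-β-substituted styrenes; by analogy with cis-cinnamates and indene the (S,S)-catalyst should give the (S)-benzylic carbon with both C–O bonds on one face (this sets the later C3 and a C2 centre that is inverted in step 5), and the basic two-phase medium spares the acetal and the acid-labile epoxide.

Step 4
Reactants: 6 3,5-bis(benzyloxy)phenol
Product: 7 3,5-bis(benzyloxy)-2-bromophenol
Conditions: NBS (1.0 equiv), i-Pr2NH (10 mol %), CH2Cl2, −78 → 0 °C
Reagents that add atoms: N-bromosuccinimide, O=C1CCC(=O)N1Br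
Why: Amine-catalysed NBS bromination of phenols is ortho-selective, and C2 (two equivalent sites, flanked by OH and OBn) is also less hindered than C4 between two benzyloxy groups, so one equivalent at low temperature should give the 2-bromophenol.

Step 5
Reactants: 5 (2S,3S)-2-[4-(benzyloxy)phenyl]-3-(diethoxymethyl)oxirane; 7 3,5-bis(benzyloxy)-2-bromophenol
Product: 8 (2S,3R)-3-[3,5-bis(benzyloxy)-2-bromophenoxy]-3-[4-(benzyloxy)phenyl]-1,1-diethoxypropan-2-ol (syn)
Conditions: Cs2CO3 (20 mol %), DMF, 70 °C
Reagents that add atoms: none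
Why: Base-catalysed SN2 opening of an aryl epoxide by a phenoxide takes place at the benzylic carbon (activated by the 4-benzyloxyphenyl group, whereas the other carbon is deactivated and shielded by the acetal) with inversion, which turns the cis-epoxide into the syn aryloxy alcohol with the (R)-configuration of the later C2 and an untouched C3.

Step 6
Reactants: 9 (−)-epicatechin
Product: 10 (2R,3R)-5,7-bis(benzyloxy)-2-[3,4-bis(benzyloxy)phenyl]chroman-3-ol
Conditions: BnBr (4.4 equiv), K2CO3, DMF, 0 °C → rt, Ar
Reagents that add atoms: benzyl bromide, BrCc1ccccc1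
Why: Williamson etherification with carbonate as base alkylates only the four phenols and leaves the aliphatic 3-OH free, and the mild base under inert gas should not epimerise C2.

Step 7
Reactants: 10 (2R,3R)-5,7-bis(benzyloxy)-2-[3,4-bis(benzyloxy)phenyl]chroman-3-ol
Product: 11 (2R,3R)-5,7-bis(benzyloxy)-2-[3,4-bis(benzyloxy)phenyl]-8-bromochroman-3-ol
Conditions: NBS (1.0 equiv), CH2Cl2, −78 °C → rt
Reagents that add atoms: N-bromosuccinimide, O=C1CCC(=O)N1Br
Why: Electrophilic aromatic bromination of benzylated flavan-3-ols takes place at C8 of the phloroglucinol ring, the most nucleophilic and less crowded site next to the tied-back ring oxygen, which leaves C6 as the only free position of ring D.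

Step 8
Reactants: 11 (2R,3R)-5,7-bis(benzyloxy)-2-[3,4-bis(benzyloxy)phenyl]-8-bromochroman-3-ol; 12 3,4,5-tris(benzyloxy)benzoic acid
Product: 13 (2R,3R)-5,7-bis(benzyloxy)-2-[3,4-bis(benzyloxy)phenyl]-8-bromochroman-3-yl 3,4,5-tris(benzyloxy)benzoate
Conditions: DCC, DMAP (cat.), CH2Cl2, rt
Reagents that add atoms: none
Why: Steglich esterification acylates the only free hydroxy group, the C–O bond at C3 is not broken so its configuration is retained, and this galloylation is standard for benzylated flavan-3-ols.

Step 9
Reactants: 8 (2S,3R)-3-[3,5-bis(benzyloxy)-2-bromophenoxy]-3-[4-(benzyloxy)phenyl]-1,1-diethoxypropan-2-ol; 13 (2R,3R)-5,7-bis(benzyloxy)-2-[3,4-bis(benzyloxy)phenyl]-8-bromochroman-3-yl 3,4,5-tris(benzyloxy)benzoate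
Product: 16 8-bromo-5,7,4'-tri-O-benzylepiafzelechin-(4β→6)-8-bromo-5,7,3',4'-tetra-O-benzylepicatechin 3-O-(3,4,5-tri-O-benzylgallate), via 4-ethoxyflavan-3-ol 14 (not isolated), via flavan-4-yl cation 15 (not isolated)
Conditions: 13 (3 equiv), TMSOTf (0.3 equiv), 4 Å MS, CH2Cl2, −78 → −20 °C, slow addition of 8; aq NaHCO3
Reagents that add atoms: none
Why: Proposed new method: TMSOTf ionises the diethyl acetal of 8 to the C4 oxocarbenium ion, the one free ortho carbon of the tethered phloroglucinol ether attacks it (intramolecular Friedel–Crafts alkylation, 6-exo-trig at the C=O+ carbon with the arene bond C4a–C8a inside the new ring) to give 14, loss of the second ethoxy group gives the A-ring-stabilised cation 15, and C6 of 13 captures it, so that one acetal carbon is arylated twice and the pyran ring, C4–C4a and the C4–C6 interflavan bond arise in one flask. The closest known reaction types are the acid-induced cyclisation of 3-aryloxypropanal acetals to 4-alkoxychromans and the Lewis acid coupling of 4-alkoxyflavan-3-ols with C8-halogenated flavan-3-ol nucleophiles at C6; new is only their merger, with an open-chain acetal as the source of the flavan-4-yl cation. Should 13 intercept the first oxocarbenium ion, the D-ring-stabilised cation formed after loss of ethanol is closed by the same ortho carbon, so both orders of events converge on 16. C4 is the only new stereocentre and is set by the substrate: in half-chair 15 the 2-aryl group and the 3-OH both lie on the α face, so 13 should add from the β face (3,4-trans), and the quasi-axial 4β-aryl group also avoids the peri 5-OBn group, so that reversible bond formation would lead to the same epimer. Site selectivity rests on the two bromine atoms: in 13 only C6 is left on the nucleophilic ring, in 8 only one ortho carbon can close the ring and the later C8 is blocked, and the remaining self-condensation at the hindered C6 of 14 is held down by slow addition of 8 to an excess of 13. The acetal oxygens are more basic and the acetal ionises far more easily than the benzylic aryl ether C2–O1 (itself deactivated by the β-hydroxy group), so C2 and C3 should pass through unchanged at low temperature, and the benzyl ethers and the gallate ester tolerate catalytic silyl triflate.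

Step 10
Reactants: 16 8-bromo-5,7,4'-tri-O-benzylepiafzelechin-(4β→6)-8-bromo-5,7,3',4'-tetra-O-benzylepicatechin 3-O-(3,4,5-tri-O-benzylgallate)
Product: 17 (−)-epiafzelechin-(4β→6)-(−)-epicatechin 3-O-gallate (upper unit 2R,3R,4S; lower unit 2R,3R), the target
Conditions: H2 (1 atm), 20 % Pd(OH)2/C, NaOAc (2.2 equiv), THF/MeOH/H2O, rt
Reagents that add atoms: none
Why: Catalytic hydrogenolysis over Pearlman's catalyst removes all ten O-benzyl groups and both aryl bromides in one operation, the acetate buffer takes up the HBr that could cleave the acid-labile interflavan bond, and no stereocentre or ester is affected.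

**Compound list**

1 | 1-(benzyloxy)-4-iodobenzene | Ic1ccc(OCc2ccccc2)cc1 | starting material
2 | 3,3-diethoxyprop-1-yne | C#CC(OCC)OCC | starting material
3 | 1-(benzyloxy)-4-(3,3-diethoxyprop-1-yn-1-yl)benzene | CCOC(OCC)C#Cc1ccc(OCc2ccccc2)cc1 | intermediate
4 | 1-(benzyloxy)-4-[(1Z)-3,3-diethoxyprop-1-en-1-yl]benzene | CCOC(OCC)/C=C\c1ccc(OCc2ccccc2)cc1 | intermediate
5 | (2S,3S)-2-[4-(benzyloxy)phenyl]-3-(diethoxymethyl)oxirane (cis) | CCOC(OCC)[C@H]1O[C@H]1c1ccc(OCc2ccccc2)cc1 | intermediate
6 | 3,5-bis(benzyloxy)phenol | Oc1cc(OCc2ccccc2)cc(OCc2ccccc2)c1 | starting material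
7 | 3,5-bis(benzyloxy)-2-bromophenol | Oc1cc(OCc2ccccc2)cc(OCc2ccccc2)c1Br | intermediate
8 | (2S,3R)-3-[3,5-bis(benzyloxy)-2-bromophenoxy]-3-[4-(benzyloxy)phenyl]-1,1-diethoxypropan-2-ol | CCOC(OCC)[C@@H](O)[C@H](Oc1cc(OCc2ccccc2)cc(OCc2ccccc2)c1Br)c1ccc(OCc2ccccc2)cc1 | intermediate
9 | (−)-epicatechin, (2R,3R) | O[C@@H]1Cc2c(O)cc(O)cc2O[C@@H]1c1ccc(O)c(O)c1 | starting material
10 | (2R,3R)-5,7-bis(benzyloxy)-2-[3,4-bis(benzyloxy)phenyl]chroman-3-ol | O[C@@H]1Cc2c(OCc3ccccc3)cc(OCc3ccccc3)cc2O[C@@H]1c1ccc(OCc2ccccc2)c(OCc2ccccc2)c1 | intermediate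
11 | (2R,3R)-5,7-bis(benzyloxy)-2-[3,4-bis(benzyloxy)phenyl]-8-bromochroman-3-ol | O[C@@H]1Cc2c(OCc3ccccc3)cc(OCc3ccccc3)c(Br)c2O[C@@H]1c1ccc(OCc2ccccc2)c(OCc2ccccc2)c1 | intermediate
12 | 3,4,5-tris(benzyloxy)benzoic acid | OC(=O)c1cc(OCc2ccccc2)c(OCc2ccccc2)c(OCc2ccccc2)c1 | starting material
13 | (2R,3R)-5,7-bis(benzyloxy)-2-[3,4-bis(benzyloxy)phenyl]-8-bromochroman-3-yl 3,4,5-tris(benzyloxy)benzoate | O=C(O[C@@H]1Cc2c(OCc3ccccc3)cc(OCc3ccccc3)c(Br)c2O[C@@H]1c1ccc(OCc2ccccc2)c(OCc2ccccc2)c1)c1cc(OCc2ccccc2)c(OCc2ccccc2)c(OCc2ccccc2)c1 | intermediate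
14 | 8-bromo-5,7,4'-tri-O-benzyl-4β-ethoxyepiafzelechin (2,3-cis, 3,4-trans drawn; C4 is lost again on ionisation) | CCO[C@H]1c2c(OCc3ccccc3)cc(OCc3ccccc3)c(Br)c2O[C@H](c2ccc(OCc3ccccc3)cc2)[C@@H]1O | intermediate (not isolated)
15 | 8-bromo-5,7,4'-tri-O-benzylepiafzelechin-4-yl cation | [CH+]1c2c(OCc3ccccc3)cc(OCc3ccccc3)c(Br)c2O[C@H](c2ccc(OCc3ccccc3)cc2)[C@@H]1O | intermediate (not isolated)
16 | 8-bromo-5,7,4'-tri-O-benzylepiafzelechin-(4β→6)-8-bromo-5,7,3',4'-tetra-O-benzylepicatechin 3-O-(3,4,5-tri-O-benzylgallate) | O=C(O[C@@H]1Cc2c(c(Br)c(OCc3ccccc3)c([C@H]3c4c(OCc5ccccc5)cc(OCc5ccccc5)c(Br)c4O[C@H](c4ccc(OCc5ccccc5)cc4)[C@@H]3O)c2OCc2ccccc2)O[C@@H]1c1ccc(OCc2ccccc2)c(OCc2ccccc2)c1)c1cc(OCc2ccccc2)c(OCc2ccccc2)c(OCc2ccccc2)c1 | intermediate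
17 | (−)-epiafzelechin-(4β→6)-(−)-epicatechin 3-O-gallate | O=C(O[C@@H]1Cc2c(cc(O)c([C@H]3c4c(O)cc(O)cc4O[C@H](c4ccc(O)cc4)[C@@H]3O)c2O)O[C@@H]1c1ccc(O)c(O)c1)c1cc(O)c(O)c(O)c1 | target

**Step count**

Total step count: 10.
Longest linear sequence: 6 steps (1, 2, 3, 5, 9, 10).

**Steps most likely to fail**

1. Step 9 (labelled step).
   - What may go wrong: ionisation of the benzylic C2–O1 ether may compete with that of the acetal, causing loss of the phenol or epimerisation at C2. The hindered, bromine-deactivated C6 of 13 may capture the cation slowly, and self-condensation then takes over.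
   - Fallback (known chemistry; the cascade is taken apart and the leaving group changed): it sets out from 8. Catalytic camphorsulfonic acid in CH2Cl2/EtOH at high dilution closes the ring alone, with ethanol re-trapping the cation, and 14 is isolated.
   - Acid-catalysed thiolysis of 14 with thiophenol gives 8-bromo-5,7,4'-tri-O-benzyl-4β-(phenylsulfanyl)epiafzelechin F1.
   - Thiophilic activation of F1 with AgBF4 in the presence of excess 13, under essentially neutral conditions, forms the interflavan bond. The route is rejoined at 16.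

2. Step 3.
   - What may go wrong: the stepwise oxygen transfer to the very electron-rich styrene may allow bond rotation (cis-to-trans leakage) and erode facial selectivity. The epoxide may also open during aqueous work-up or on silica.
   - Fallback (control by the catalyst is replaced by resolution through the chiral coupling partner): it sets out from 4. Dimethyldioxirane in acetone at 0 °C transfers oxygen in a concerted, neutral step with a volatile by-product. It gives the racemic cis-epoxide, that is 5 together with (2R,3R)-2-[4-(benzyloxy)phenyl]-3-(diethoxymethyl)oxirane F2.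
   - Step 5 then gives 8 together with its enantiomer, the (2R,3S)-hydroxy acetal F3.
   - In step 9 the enantiopure 13 converts the two enantiomers into 16 and the diastereomeric protected ent-epiafzelechin-(4α→6)-epicatechin gallate F4, which is removed by chromatography. The route is rejoined at 16.

3. Step 5.
   - What may go wrong: SN2 attack of the ortho-bromo-hindered phenoxide on the cis-disubstituted epoxide may be sluggish. Forcing conditions could bring partial SN1 character, loss of configuration at C2, or decomposition of the epoxide.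
   - Fallback (the cap is installed after ring closure): it sets out from 5 and the unhindered phenol 6. Under the conditions of step 5 these give (2S,3R)-3-[3,5-bis(benzyloxy)phenoxy]-3-[4-(benzyloxy)phenyl]-1,1-diethoxypropan-2-ol F5.
   - Catalytic camphorsulfonic acid in CH2Cl2/EtOH at high dilution cyclises it to 5,7,4'-tri-O-benzyl-4β-ethoxyepiafzelechin F6.
   - NBS at −78 °C brominates C8, the established preferred site of benzylated flavan-3-ols. The route is rejoined at 14, which is isolated here and coupled with 13 under the conditions of step 9.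

**Further compounds**

F1 | step 9 | 8-bromo-5,7,4'-tri-O-benzyl-4β-(phenylsulfanyl)epiafzelechin | c1ccccc1S[C@H]1c2c(OCc3ccccc3)cc(OCc3ccccc3)c(Br)c2O[C@H](c2ccc(OCc3ccccc3)cc2)[C@@H]1O
F2 | step 3 | (2R,3R)-2-[4-(benzyloxy)phenyl]-3-(diethoxymethyl)oxirane | CCOC(OCC)[C@@H]1O[C@@H]1c1ccc(OCc2ccccc2)cc1
F3 | step 3 | (2R,3S)-3-[3,5-bis(benzyloxy)-2-bromophenoxy]-3-[4-(benzyloxy)phenyl]-1,1-diethoxypropan-2-ol | CCOC(OCC)[C@H](O)[C@@H](Oc1cc(OCc2ccccc2)cc(OCc2ccccc2)c1Br)c1ccc(OCc2ccccc2)cc1
F4 | step 3 | 8-bromo-5,7,4'-tri-O-benzyl-ent-epiafzelechin-(4α→6)-8-bromo-5,7,3',4'-tetra-O-benzylepicatechin 3-O-(3,4,5-tri-O-benzylgallate) | O=C(O[C@@H]1Cc2c(c(Br)c(OCc3ccccc3)c([C@@H]3c4c(OCc5ccccc5)cc(OCc5ccccc5)c(Br)c4O[C@@H](c4ccc(OCc5ccccc5)cc4)[C@H]3O)c2OCc2ccccc2)O[C@@H]1c1ccc(OCc2ccccc2)c(OCc2ccccc2)c1)c1cc(OCc2ccccc2)c(OCc2ccccc2)c(OCc2ccccc2)c1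
F5 | step 5 | (2S,3R)-3-[3,5-bis(benzyloxy)phenoxy]-3-[4-(benzyloxy)phenyl]-1,1-diethoxypropan-2-ol | CCOC(OCC)[C@@H](O)[C@H](Oc1cc(OCc2ccccc2)cc(OCc2ccccc2)c1)c1ccc(OCc2ccccc2)cc1
F6 | step 5 | 5,7,4'-tri-O-benzyl-4β-ethoxyepiafzelechin | CCO[C@H]1c2c(OCc3ccccc3)cc(OCc3ccccc3)cc2O[C@H](c2ccc(OCc3ccccc3)cc2)[C@@H]1O
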